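**Retrosynthetic overview**
- Feature: C1 of ring D is bonded to the ring C oxygen, which sits ortho to the ring C hydroxyl. C1 can be carried as a carboxyl carbon, so the crowded C–O–D diaryl ether starts as a phenolic ester. Ring D numbering: C1 bears the oxygen, C2 lies between the two substituents, C3 bears the ethano bridge to ring A.
- Last disconnections: O-debenzylation, then dehydrogenation of ring D (a cyclohexa-1,3-diene). Before these, C1=C2 comes from ester methylenation and enol ether–diene ring-closing metathesis inside a 21-membered aryl macrolactone.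
- The lactone comes from a phenolic seco acid. Its B–C ethano bridge is cut by B-alkyl Suzuki coupling, so no alkene reduction is needed once the diene is present. The (Z)-dienoate chain is cut by Johnson–Claisen rearrangement of a divinyl carbinol, and the A–O–B ether by Ullmann coupling.
- Ring order: A, B and C are bought. The 21-membered lactone comes first, then the six-membered ring D and, by contraction, the 19-membered macrocycle, then aromatisation of ring D.

Key step: step 10

Remark on the chemistry: the target has no stereocentre, and the only stereochemical element is the Z geometry of the trisubstituted alkene of the dienyl chain (vinyl cis to the ester-bearing chain). The sigmatropic step is assumed to give both geometric isomers, so they are sorted on the small A–B fragment.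

Step 1
Reactants: 1 isoferulic acid
Product: 3 methyl 3-(3-hydroxy-4-methoxyphenyl)propanoate, via dihydroisoferulic acid 2 (not isolated)
Conditions: H2 (1 atm), Pd/C (10 wt %), MeOH, rt; filter; then H2SO4 (cat.), reflux
Reagents that add atoms: methanol, CO
Why: Heterogeneous hydrogenation saturates only the cinnamate alkene, and Fischer esterification in the same methanol then gives the ester.

Step 2
Reactants: 3 methyl 3-(3-hydroxy-4-methoxyphenyl)propanoate; 4 1-bromo-4-iodobenzene
Product: 5 methyl 3-[3-(4-bromophenoxy)-4-methoxyphenyl]propanoate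
Conditions: CuI (10 mol %), N,N-dimethylglycine·HCl (30 mol %), Cs2CO3 (2 equiv), 4 (1.5 equiv), dioxane, 90 °C
Reagents that add atoms: none
Why: In this ligand-assisted Ullmann diaryl ether coupling the C–I bond of 4 reacts well ahead of C–Br, so the bromide is kept for step 7.

Step 3
Reactants: 5 methyl 3-[3-(4-bromophenoxy)-4-methoxyphenyl]propanoate
Product: 6 3-{2-[3-(4-bromophenoxy)-4-methoxyphenyl]ethyl}penta-1,4-dien-3-ol
Conditions: CH2=CHMgBr (3.5 equiv), THF, −20 to 0 °C, ester added to the reagent; then H2O
Reagents that add atoms: vinylmagnesium bromide, C=C[Mg]Br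
Why: Double 1,2-addition of the Grignard reagent to the ester passes through the vinyl ketone, inverse addition at low temperature holds back conjugate addition, and the aryl bromide does not exchange with a vinyl Grignard reagent.

Step 4
Reactants: 6 3-{2-[3-(4-bromophenoxy)-4-methoxyphenyl]ethyl}penta-1,4-dien-3-ol; 7 triethyl orthoacetate
Product: 9 ethyl (4Z)-5-{2-[3-(4-bromophenoxy)-4-methoxyphenyl]ethyl}hepta-4,6-dienoate, via ketene acetal 8 (not isolated)
Conditions: 7 (10 equiv), EtCO2H (10 mol %), 138 °C, EtOH distilled off; crude isomer mixture then maleic anhydride, toluene, 50 °C; SiO2 chromatography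
Reagents that add atoms: none
Why: The Johnson–Claisen rearrangement through a chair transition state should give both alkene isomers because vinyl and CH2CH2Ar compete for the pseudo-axial site, and only the unwanted E isomer can reach the s-cis diene conformation, so the Diels–Alder scavenger removes it and leaves the Z isomer.

Step 5
Reactants: 10 4-(benzyloxy)-3-hydroxybenzaldehyde
Product: 11 4-(benzyloxy)-3-(tert-butyldimethylsilyloxy)benzaldehyde
Conditions: TBSCl (1.2 equiv), imidazole (2.5 equiv), DMF, rt
Reagents that add atoms: tert-butyldimethylsilyl chloride, CC(C)(C)[Si](C)(C)Cl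
Why: Standard silylation masks the ring C phenol, which must stay distinct from the benzyl-protected oxygen until the lactonisation.

Step 6
Reactants: 11 4-(benzyloxy)-3-(tert-butyldimethylsilyloxy)benzaldehyde
Product: 12 1-(benzyloxy)-2-(tert-butyldimethylsilyloxy)-4-vinylbenzene
Conditions: MePPh3Br (1.3 equiv), n-BuLi (1.25 equiv), THF, 0 °C; then 11, 0 °C to rt
Reagents that add atoms: methyltriphenylphosphonium bromide, C[P+](c1ccccc1)(c1ccccc1)c1ccccc1.[Br-]
Why: Wittig methylenation with the preformed ylide converts the aldehyde into the styrene without harming the aryl silyl ether.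

Step 7
Reactants: 12 1-(benzyloxy)-2-(tert-butyldimethylsilyloxy)-4-vinylbenzene; 9 ethyl (4Z)-5-{2-[3-(4-bromophenoxy)-4-methoxyphenyl]ethyl}hepta-4,6-dienoate
Product: 14 ethyl (4Z)-5-{2-[3-(4-{2-[4-(benzyloxy)-3-(tert-butyldimethylsilyloxy)phenyl]ethyl}phenoxy)-4-methoxyphenyl]ethyl}hepta-4,6-dienoate, via B-alkyl-9-BBN borane 13 (not isolated)
Conditions: 12 (1.2 equiv), 9-BBN (1.15 equiv), THF, rt; then 3 M aq. K3PO4, 9, PdCl2(dppf) (5 mol %), THF/DMF, 50 °C
Reagents that add atoms: 9-borabicyclo[3.3.1]nonane, B1C2CCCC1CCC2 (its boron cage stays in 13 only)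
Why: Anti-Markovnikov hydroboration of the styrene is finished and all B–H is consumed before diene 9 is added, and the B-alkyl Suzuki–Miyaura coupling then forms the B–C ethano bridge directly, so no later alkene reduction can touch the diene.

Step 8
Reactants: 14 ethyl (4Z)-5-{2-[3-(4-{2-[4-(benzyloxy)-3-(tert-butyldimethylsilyloxy)phenyl]ethyl}phenoxy)-4-methoxyphenyl]ethyl}hepta-4,6-dienoate
Product: 15 (4Z)-5-{2-[3-(4-{2-[4-(benzyloxy)-3-hydroxyphenyl]ethyl}phenoxy)-4-methoxyphenyl]ethyl}hepta-4,6-dienoic acid (seco acid)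
Conditions: LiOH·H2O (10 equiv), THF/MeOH/H2O, 45 °C; then cold 1 M HCl to pH 3
Reagents that add atoms: lithium hydroxide, [Li+].[OH-]
Why: Saponification of the ethyl ester and hydroxide attack at silicon of the aryl silyl ether (phenoxide as leaving group) take place in one operation, while the benzyl ether and the diene are inert to base.

Step 9
Reactants: 15 seco acid
Product: 17 21-membered (Z)-dienyl macrolactone (aryl ester of the ring C 3-oxygen; chain O–C1(=O)–C6H2–C5H2–C4H=C3(CH=CH2)–CH2CH2–ring A), via mixed anhydride 16 (not isolated)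
Conditions: 2,4,6-trichlorobenzoyl chloride (1.05 equiv), Et3N (1.2 equiv), THF, 0 °C to rt; then syringe-pump addition over 12 h to DMAP (6 equiv), toluene (final 1 mM), 60 °C
Reagents that add atoms: 2,4,6-trichlorobenzoyl chloride, O=C(Cl)c1c(Cl)cc(Cl)cc1Cl (stays in 16 only)
Why: In this Yamaguchi macrolactonisation the carboxylate takes the hindered acid chloride faster than the phenol does, DMAP passes the unhindered acyl group to the phenol, and slow addition at high dilution favours ring closure over oligomerisation.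

Step 10
Reactants: 17 21-membered (Z)-dienyl macrolactone
Product: 19 19-membered macrocycle with ring D as a 1-aryloxy-3-alkylcyclohexa-1,3-diene, via aryl enol ether 18 (not isolated)
Conditions: Tebbe reagent Cp2Ti(CH2)(Cl)AlMe2 (1.5 equiv, 0.5 M in toluene), pyridine (cat.), THF/toluene, −40 °C to rt; 15 % aq. NaOH at −10 °C, filtration through basic Al2O3, solvent exchange; then second-generation Grubbs catalyst (H2IMes)(PCy3)Cl2Ru=CHPh (15 mol %), degassed toluene (1 mM), 70 °C, argon sparge
Reagents that add atoms: Tebbe reagent Cp2Ti(CH2)(Cl)AlMe2, C[Al](C)C[Ti+2]Cl.c1cc[cH-]c1.c1cc[cH-]c1 (its CH2 stays in 18 only)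
Why: Proposed new method: Cp2Ti=CH2, set free from the reagent by pyridine, undergoes [2+2] addition and cycloreversion at the only carbonyl group to give aryl enol ether 18 and Cp2TiO, after which the ruthenium benzylidene exchanges at the monosubstituted vinyl group, the resulting vinylalkylidene adds [2+2] to the C1=CH2 alkene with ruthenium at the CH2 end, and cycloreversion leaves the C1=C2 bond and a ruthenium methylidene that continues the cycle with loss of ethene. The closest known reactions are the methylenation of aryl esters with this titanium reagent, the ring-closing metathesis of acyclic alkyl and silyl enol ethers with terminal alkenes under the same ruthenium catalyst, and metathesis–aromatisation routes to benzenes, whereas an aryl ester held in a macrolactone and a conjugated diene as partner are untested. The six-membered ring (C1 to C6) closes by transannular ring-closing metathesis, and the 19-membered macrocycle is not closed end to end but results from contraction of the 21-membered ring, since the new bond takes C4, C5 and C6 out of the perimeter. No stereocentre is formed. The step needs initiation at the vinyl group only and ring closure ahead of intermolecular metathesis: the first follows from the substitution pattern (one monosubstituted, one 1,1-disubstituted donor and one trisubstituted alkene), the second from the Z geometry at C3=C4, which holds C2 and C1 on the same side within reach of a six-membered ring, and from 1 mM dilution. The non-aromatic ring D also defers the cyclophane strain to step 11, where aromatisation pays for it.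

Step 11
Reactants: 19 cyclohexadiene macrocycle
Product: 20 O-benzyl ether of the target (ring D aromatic)
Conditions: DDQ (1.05 equiv), toluene, 0 °C to rt
Reagents that add atoms: none
Why: DDQ dehydrogenation by hydride abstraction from the C5/C6 methylenes of the electron-rich aryloxydiene, followed by proton loss, is far faster than oxidation of the benzyl ether or of the bibenzyl CH2 groups at this temperature and stoichiometry.

Step 12
Reactants: 20 O-benzyl ether of the target
Product: 21 target CNP0132125.0
Conditions: H2 (1 atm), Pd/C (10 wt %), EtOAc/EtOH, rt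
Reagents that add atoms: none
Why: Catalytic hydrogenolysis cleaves the benzylic C–O bond only, since the diaryl ethers and the methyl ether are inert.

**Compound list**
1 | isoferulic acid, (E)-3-(3-hydroxy-4-methoxyphenyl)prop-2-enoic acid | COc1ccc(/C=C/C(=O)O)cc1O | starting material
2 | dihydroisoferulic acid, 3-(3-hydroxy-4-methoxyphenyl)propanoic acid | COc1ccc(CCC(=O)O)cc1O | intermediate
3 | methyl 3-(3-hydroxy-4-methoxyphenyl)propanoate | COC(=O)CCc1ccc(OC)c(O)c1 | intermediate
4 | 1-bromo-4-iodobenzene | Brc1ccc(I)cc1 | starting material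
5 | methyl 3-[3-(4-bromophenoxy)-4-methoxyphenyl]propanoate | COC(=O)CCc1ccc(OC)c(Oc2ccc(Br)cc2)c1 | intermediate
6 | 3-{2-[3-(4-bromophenoxy)-4-methoxyphenyl]ethyl}penta-1,4-dien-3-ol | C=CC(O)(C=C)CCc1ccc(OC)c(Oc2ccc(Br)cc2)c1 | intermediate
7 | triethyl orthoacetate | CCOC(C)(OCC)OCC | starting material
8 | ketene acetal, 1-ethoxyvinyl ether of 6 | C=C(OCC)OC(C=C)(C=C)CCc1ccc(OC)c(Oc2ccc(Br)cc2)c1 | intermediate
9 | ethyl (4Z)-5-{2-[3-(4-bromophenoxy)-4-methoxyphenyl]ethyl}hepta-4,6-dienoate | CCOC(=O)CC/C=C(\C=C)CCc1ccc(OC)c(Oc2ccc(Br)cc2)c1 | intermediate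
10 | 4-(benzyloxy)-3-hydroxybenzaldehyde | O=Cc1ccc(OCc2ccccc2)c(O)c1 | starting material
11 | 4-(benzyloxy)-3-(tert-butyldimethylsilyloxy)benzaldehyde | O=Cc1ccc(OCc2ccccc2)c(O[Si](C)(C)C(C)(C)C)c1 | intermediate
12 | 1-(benzyloxy)-2-(tert-butyldimethylsilyloxy)-4-vinylbenzene | C=Cc1ccc(OCc2ccccc2)c(O[Si](C)(C)C(C)(C)C)c1 | intermediate
13 | B-{2-[4-(benzyloxy)-3-(tert-butyldimethylsilyloxy)phenyl]ethyl}-9-BBN | CC(C)(C)[Si](C)(C)Oc1cc(CCB2C3CCCC2CCC3)ccc1OCc1ccccc1 | intermediate
14 | ethyl (4Z)-5-{2-[3-(4-{2-[4-(benzyloxy)-3-(tert-butyldimethylsilyloxy)phenyl]ethyl}phenoxy)-4-methoxyphenyl]ethyl}hepta-4,6-dienoate | CCOC(=O)CC/C=C(\C=C)CCc1ccc(OC)c(Oc2ccc(CCc3ccc(OCc4ccccc4)c(O[Si](C)(C)C(C)(C)C)c3)cc2)c1 | intermediate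
15 | (4Z)-5-{2-[3-(4-{2-[4-(benzyloxy)-3-hydroxyphenyl]ethyl}phenoxy)-4-methoxyphenyl]ethyl}hepta-4,6-dienoic acid | OC(=O)CC/C=C(\C=C)CCc1ccc(OC)c(Oc2ccc(CCc3ccc(OCc4ccccc4)c(O)c3)cc2)c1 | intermediate
16 | mixed anhydride of 15 with 2,4,6-trichlorobenzoic acid | O=C(CC/C=C(\C=C)CCc1ccc(OC)c(Oc2ccc(CCc3ccc(OCc4ccccc4)c(O)c3)cc2)c1)OC(=O)c1c(Cl)cc(Cl)cc1Cl | intermediate
17 | 21-membered (Z)-dienyl macrolactone | COc1ccc2cc1Oc1ccc(cc1)CCc1ccc(OCc3ccccc3)c(c1)OC(=O)CC/C=C(\C=C)CC2 | intermediate
18 | aryl enol ether macrocycle (C=O of 17 replaced by C=CH2) | COc1ccc2cc1Oc1ccc(cc1)CCc1ccc(OCc3ccccc3)c(c1)OC(=C)CC/C=C(\C=C)CC2 | intermediate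
19 | 19-membered macrocycle, ring D as 1-aryloxy-3-alkylcyclohexa-1,3-diene | COc1ccc2cc1Oc1ccc(cc1)CCc1ccc(OCc3ccccc3)c(c1)OC1=CC(=CCC1)CC2 | intermediate
20 | O-benzyl ether of the target | COc1ccc2cc1Oc1ccc(cc1)CCc1ccc(OCc3ccccc3)c(c1)Oc1cccc(c1)CC2 | intermediate
21 | CNP0132125.0 | COc1ccc2cc1Oc1ccc(cc1)CCc1ccc(O)c(c1)Oc1cccc(c1)CC2 | target

Total step count: 12. Longest linear sequence: 10 steps (steps 1–4 and 7–12, from 1).

**Steps most likely to fail**

**Step 10.**
- What may go wrong: the stabilised ruthenium vinylalkylidene may stall before it engages the hindered, electron-rich enol ether alkene. Intermolecular metathesis of the vinyl groups, hydrolysis of the enol ether on handling, or capture of the diene by the titanium methylidene could then take over.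
- Fallback: it uses known chemistry only, sets out from 4 and from borane 13, and comes back at 21. Isovanillin is coupled with 4 under the conditions of step 2 to give 3-(4-bromophenoxy)-4-methoxybenzaldehyde F1. B-alkyl Suzuki coupling of F1 with 13 as in step 7 gives the silyl-protected bibenzyl aldehyde F2, and TBAF in THF frees the ring C phenol aldehyde F3. Chan–Lam coupling of F3 with 3-formylphenylboronic acid (Cu(OAc)2, pyridine, 4 Å sieves, CH2Cl2, air) brings in an aromatic ring D as tetra-aryl dialdehyde F4. McMurry macrocyclisation with low-valent titanium (TiCl4, Zn, pyridine, THF, reflux, slow addition) closes the A–D bridge as macrocyclic stilbene F5. H2 over Pd/C then saturates the stilbene and cleaves the benzyl ether in one operation to give 21.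

**Step 4.**
- What may go wrong: geometric selectivity in the sigmatropic shift may be poor, because the vinyl group may prefer the pseudo-equatorial site. Material is also lost when the isomers are sorted.
- Fallback: it sets out from 5 and comes back at 9, and it replaces one vinyl group by a slimmer surrogate. Ester 5 is turned into Weinreb amide F6 (MeNH(OMe)·HCl, i-PrMgCl, THF, −10 °C). CH2=CHMgBr gives vinyl ketone F7, and HC≡CMgBr adds 1,2 to give racemic enynol F8. Heating with 7 and EtCO2H forms enynyl ketene acetal F9, which rearranges through its alkene arm to (4Z)-enyne ester F10. The rod-like ethynyl group takes the pseudo-axial site, which ends cis to the ester chain. Semi-hydrogenation (H2, Pd/CaCO3 poisoned with Pb(OAc)2, quinoline, EtOAc) turns ethynyl into vinyl and gives 9.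

**Step 9.**
- What may go wrong: intermolecular acylation (cyclic dimer, oligomers) or aroylation of the phenol may outrun closure of the 21-membered ring.
- Fallback: it sets out from 9 and 10 and comes back at 20. Ring D is built in the open chain, still by the ester-to-arene metathesis, and the macrocycle is closed last at the B–C bridge. Ester 9 is saponified (LiOH) to bromo dienoic acid F11, which is esterified with 10 (EDC·HCl, DMAP, CH2Cl2) to give open-chain aryl ester aldehyde F12. Cp2Ti(CH2)(Cl)AlMe2 (2.5 equiv) methylenates both the aldehyde and the ester to give styrenyl enol ether F13. (H2IMes)(PCy3)Cl2Ru=CHPh closes the six-membered ring to open-chain cyclohexadiene F14, and DDQ gives bromo styrene diaryl ether F15. 9-BBN adds to the styrene, now the only alkene, to give bromo borane F16. Intramolecular B-alkyl Suzuki coupling (PdCl2(dppf), aq. K3PO4, THF/DMF, slow addition) then forms the B–C ethano bridge and gives 20.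

**Further compounds**
F1 | step 10 | 3-(4-bromophenoxy)-4-methoxybenzaldehyde | COc1ccc(C=O)cc1Oc1ccc(Br)cc1
F2 | step 10 | 3-(4-{2-[4-(benzyloxy)-3-(tert-butyldimethylsilyloxy)phenyl]ethyl}phenoxy)-4-methoxybenzaldehyde | COc1ccc(C=O)cc1Oc1ccc(CCc2ccc(OCc3ccccc3)c(O[Si](C)(C)C(C)(C)C)c2)cc1
F3 | step 10 | 3-(4-{2-[4-(benzyloxy)-3-hydroxyphenyl]ethyl}phenoxy)-4-methoxybenzaldehyde | COc1ccc(C=O)cc1Oc1ccc(CCc2ccc(OCc3ccccc3)c(O)c2)cc1
F4 | step 10 | 3-(4-{2-[4-(benzyloxy)-3-(3-formylphenoxy)phenyl]ethyl}phenoxy)-4-methoxybenzaldehyde | COc1ccc(C=O)cc1Oc1ccc(CCc2ccc(OCc3ccccc3)c(Oc3cccc(C=O)c3)c2)cc1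
F5 | step 10 | macrocyclic stilbene, A–D bridge CH=CH, either geometry | COc1ccc2cc1Oc1ccc(cc1)CCc1ccc(OCc3ccccc3)c(c1)Oc1cccc(c1)C=C2
F6 | step 4 | 3-[3-(4-bromophenoxy)-4-methoxyphenyl]-N-methoxy-N-methylpropanamide | CON(C)C(=O)CCc1ccc(OC)c(Oc2ccc(Br)cc2)c1
F7 | step 4 | 5-[3-(4-bromophenoxy)-4-methoxyphenyl]pent-1-en-3-one | C=CC(=O)CCc1ccc(OC)c(Oc2ccc(Br)cc2)c1
F8 | step 4 | 3-{2-[3-(4-bromophenoxy)-4-methoxyphenyl]ethyl}pent-1-en-4-yn-3-ol, racemic | C=CC(O)(C#C)CCc1ccc(OC)c(Oc2ccc(Br)cc2)c1
F9 | step 4 | 1-ethoxyvinyl ether of F8, racemic | C=C(OCC)OC(C=C)(C#C)CCc1ccc(OC)c(Oc2ccc(Br)cc2)c1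
F10 | step 4 | ethyl (4Z)-5-{2-[3-(4-bromophenoxy)-4-methoxyphenyl]ethyl}hept-4-en-6-ynoate | CCOC(=O)CC/C=C(\C#C)CCc1ccc(OC)c(Oc2ccc(Br)cc2)c1
F11 | step 9 | (4Z)-5-{2-[3-(4-bromophenoxy)-4-methoxyphenyl]ethyl}hepta-4,6-dienoic acid | OC(=O)CC/C=C(\C=C)CCc1ccc(OC)c(Oc2ccc(Br)cc2)c1
F12 | step 9 | 2-(benzyloxy)-5-formylphenyl ester of F11 | O=Cc1ccc(OCc2ccccc2)c(OC(=O)CC/C=C(\C=C)CCc2ccc(OC)c(Oc3ccc(Br)cc3)c2)c1
F13 | step 9 | bis-methylenated F12 (styrene and aryl enol ether) | C=Cc1ccc(OCc2ccccc2)c(OC(=C)CC/C=C(\C=C)CCc2ccc(OC)c(Oc3ccc(Br)cc3)c2)c1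
F14 | step 9 | open-chain 1-aryloxy-3-alkylcyclohexa-1,3-diene | C=Cc1ccc(OCc2ccccc2)c(OC2=CC(CCc3ccc(OC)c(Oc4ccc(Br)cc4)c3)=CCC2)c1
F15 | step 9 | open-chain tetra-aryl compound with ring D aromatic, ring C vinyl, ring B bromide | C=Cc1ccc(OCc2ccccc2)c(Oc2cccc(CCc3ccc(OC)c(Oc4ccc(Br)cc4)c3)c2)c1
F16 | step 9 | B-alkyl-9-BBN adduct of F15 | Brc1ccc(Oc2cc(CCc3cccc(Oc4cc(CCB5C6CCCC5CCC6)ccc4OCc4ccccc4)c3)ccc2OC)cc1
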